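## Structural features

Gnetucleistol F is a stilbenolignan built on a 2-aryl-3-hydroxymethyl-2,3-dihydrobenzofuran. Ring A (C3a, C4, C5, C6, C7, C7a) is fused through C3a–C7a to the dihydrofuran ring (O1, C2, C3); C2 carries a 4-hydroxy-3,5-dimethoxyphenyl ring, C3 a CH2OH group, C7 a methoxy group and C5 an (E)-ethenyl bridge to a 3,5-dihydroxyphenyl ring. The only stereocentres, C2 (R) and C3 (S), are adjacent and trans. The fragile elements are the benzylic C2–O1 bond, which lies para to a free phenol and can ionise to a quinone methide under acid or strong base; the E-stilbene, which rules out hydrogenolysis and is sensitive to acid and light; and three oxidisable phenols. The real difficulty is twofold: C2 and C3 must be set in absolute and relative terms, and ring A is a 1,2,3,5-tetrasubstituted benzene with O1 and the C7 methoxy group on neighbouring carbons and the stilbene para to O1. The key step uses the fact that the sequence C7a(O1)–C7(OMe)–C6(H)–C5(X) of ring A is the sequence C3–C4–C5–C6 of a 3-alkoxy-4-methoxy-6-chloropyridazine, so the two missing atoms C3a and C4 can come from a terminal alkyne hung from O1 through C2 and C3. Because that construction creates no stereocentre, C2 and C3 can be installed together earlier, in an open chain, by one stereospecific C–C bond formation.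

## Logic of the disconnections

23 ⇒ 22. Four O–Si bonds are cut. The three phenols and the primary alcohol are what make 23 fragile, so all four are masked as one kind of silyl ether and released together by buffered fluoride. This avoids a closing acid step (which an acetal on the phenols would need and which threatens C2–O1), avoids hydrogenolysis, and avoids chloromethyl ether reagents. The demand is that one near-neutral treatment cleaves both the aryl and the primary alkyl silyl ethers.

22 ⇒ 17 + 21. The C5–C(vinyl) bond is cut. This separates the resorcinol half from the core, uses the halogen that the key step leaves at C5, and fixes the E geometry beforehand in 21. The forward step must couple an electron-rich aryl chloride without touching the silyl ethers.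

17 ⇒ 15 (through 16). Bonds C3a–C7a and C4–C5 are cut and N2 is put back. Ring A and the dihydrofuran ring both disappear, leaving an acyclic ether that already carries C2 and C3. The forward step must be regiochemically unambiguous and must leave the anti C2/C3 pair untouched on heating.

15 ⇒ 12 + 14. The O1–C7a bond (ether oxygen to diazine carbon) is cut. The oxygen of 12 is the nucleophile, so the carbinol stereocentre is not involved. The demands are attack at the diazine carbon next to the methoxy group, not at the remote C–Cl, and no silyl migration in the alkoxide. The second demand is why the primary oxygen carries a triisopropylsilyl group and not a smaller silyl group, which could shift 1,3 from O to O.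

14 ⇒ 13. One C–OMe bond is cut; the forward substitution relies on the innate preference of 13 for attack at C4.

12 ⇒ 8 + 10 (through 11). The C2–C3 bond, which joins the two stereocentres, is cut. An allenylmetal addition sets both at once: C3 by chirality transfer from 8 and C2 by the anti preference of a cyclic transition state. The demands are anti selectivity with an aromatic aldehyde and configurational stability of 11.

10 ⇒ 9. One O–Si bond is cut (phenol protection).

8 ⇒ 7 ⇒ 6 ⇒ 5. In turn the S–O bond, the C(sp)–H/Si exchange and the carbinol C–H bond are cut. The single stereocentre of the small fragment is traced to a catalyst-controlled ketone reduction, which must tell an alkynyl from an alkyl substituent.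

5 ⇒ 2 + 3 (through 4), and 2 ⇒ 1. The C(O)–C(sp) bond is cut; acyl transfer through 4 stops the addition at the ketone. The O–Si bond of 2 leads back to 1.

21 ⇒ 19 + 20, and 19 ⇒ 18. The C=C bond is cut; the olefination must be E-selective and leave boron on the new alkene. Two O–Si bonds lead back to 18.

## Other disconnections considered

Alternative 1: The C2–C3 bond is cut. Ring A would be complete from the start, with the syringyl unit attached to O1 as a benzyl ether in the aryldiazoacetate A2. The dirhodium tetracarboxylate Rh2(S-PTTL)4 (divalent rhodium) would decompose A2, and the carbenoid at C3 would insert into the benzylic C2–H bond to give the cis ester A1.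
- In favour: one catalytic step would form the ring-closing C–C bond and fix C2 by catalyst control. Ring A would be bought as a brominated guaiacol-type arene, not built. The aryl bromide of A1 is a better cross-coupling partner than the chloride of 17, and on that point this plan is the better one.
- Against: such insertions are cis-selective, so C3 would have the wrong relative configuration. It would have to be epimerised through the ester enolate before reduction to CH2OH, which adds operations and puts C3 under thermodynamic control. The C7 methoxy group crowds the reactive conformer, ylide formation at the ether oxygen can compete, and a diazo transfer and a diazo compound must be handled.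
- Comparison: both plans reach a 5-halo core finished by the same coupling and deprotection. The insertion creates stereochemistry in its key step and therefore depends on selectivity at a hindered site, whereas the cycloaddition of 15 creates none. Step counts should be about equal, since the saving on ring A is spent on epimerisation, reduction and reprotection. As a late catalytic asymmetric step it is the equal of the chosen plan.

Alternative 2: The O1–C2 bond is cut. The diol A4, used as both carbinol epimers, would be ionised by acid at the benzylic carbon. The cation, stabilised by the para oxygen of the syringyl ring, would be captured by the ortho phenol of ring A to give the trans product A3.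
- In favour: the closure is stereoconvergent, so only C3 need be set beforehand. A3 already carries the free phenol and alcohol of the target and an aryl bromide. It is probably the shortest of the four plans, a genuine advantage over the chosen one.
- Against: C3, the one controlling centre, would sit next to an aryl ring and, before reduction, next to a carbonyl group, where enolisation can erode it. The trans outcome would rest on the preference of a reversible cation, not on a stereospecific event. Acid with a free para phenol can reopen the ring, and the free phenols burden the later coupling or call for reprotection.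
- Comparison: C2 would be set late under substrate control, against early under reagent control in the chosen plan. The mechanism is ionic and reversible, against pericyclic and irreversible. Step economy favours the alternative; security of enantiomeric and trans purity is judged lower.

Alternative 3: C3–C3a and O1–C7a are cut together. Pd(OAc)2 with norbornene would join the aryl iodide A7 and the cis-epoxide A6. The ortho palladacycle would open the epoxide at C3 with inversion, and the alkoxide would then close onto the ipso carbon to give A5.
- In favour: it is the most convergent plan, forming both bonds from ring A to the dihydrofuran in one catalytic operation from fragments of similar size. The methoxy group of A7 blocks the second ortho position, as this manifold requires. Inversion at C3 turns the cis-epoxide into the trans product while C2 is untouched. In convergence it is the better of the two.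
- Against: 1,2-disubstituted epoxides are far less reactive toward the palladacycle than terminal ones. The electron-rich benzylic end of A6 invites opening at C2 or rearrangement to a carbonyl compound. An enantiopure cis-epoxide is needed, and the C5 ester must be turned into the stilbene by reduction, oxidation and olefination in place of one coupling.
- Comparison: like the chosen plan it makes the stereocentres before the key step and only carries them through, so on that point they are equal. Its organometallic cascade has several selectivity demands (site of epoxide opening, ortho against ipso events), whereas the cycloaddition has none. It is expected to be comparable or slightly longer because of the ester detour.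

Key step: step 10

Assumption: benzofuran locants (O1, C2, C3, C3a, C4–C7, C7a) are used for the corresponding atoms of open-chain intermediates, and 18 and 20 are taken to be catalogue compounds.

## Route

Step 1
Reactants: 1 methyl glycolate
Product: 2 methyl 2-(triisopropylsilyloxy)acetate
Conditions: TIPSCl, imidazole, DMF, 0 °C → rt
Reagents that add atoms: chlorotriisopropylsilane, CC(C)[Si](Cl)(C(C)C)C(C)C
Why: Standard silylation of a primary alcohol; the bulky triisopropylsilyl group is chosen because it resists 1,3 O→O migration in the later alkoxide step and falls to fluoride at the end.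

Step 2
Reactants: 2 methyl 2-(triisopropylsilyloxy)acetate; 3 trimethylsilylacetylene
Product: 5 1-(triisopropylsilyloxy)-4-(trimethylsilyl)but-3-yn-2-one, via Weinreb amide 4 (not isolated)
Conditions: MeNH(OMe)·HCl, i-PrMgCl, THF, −20 °C; then LiC≡CSiMe3 (from 3, n-BuLi, THF, −78 °C), −20 → 0 °C; inverse quench into cold 1 M HCl
Reagents that add atoms: none
Why: The magnesium amide of N,O-dimethylhydroxylamine turns the ester into 4 in the flask, and the lithium acetylide adds once to give a chelated adduct that releases the ynone only on quench (Weinreb ketone synthesis); the acidic inverse quench keeps the liberated amine protonated so it cannot add to the ynone.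

Step 3
Reactants: 5 1-(triisopropylsilyloxy)-4-(trimethylsilyl)but-3-yn-2-one
Product: 6 (R)-1-(triisopropylsilyloxy)-4-(trimethylsilyl)but-3-yn-2-ol
Conditions: Ru(p-cymene)[(S,S)-TsDPEN] (1 mol %, preformed from RuCl(p-cymene)[(S,S)-TsDPEN] and KOH), i-PrOH, rt
Reagents that add atoms: none
Why: Noyori asymmetric transfer hydrogenation with a divalent ruthenium catalyst that delivers hydride and proton together; the catalyst tells the alkynyl from the sp3 substituent as in methyl alkynyl ketones, which with the (S,S) ligand should give the R alcohol here (the descriptor changes only because CH2OSi outranks the alkyne).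

Step 4
Reactants: 6 (R)-1-(triisopropylsilyloxy)-4-(trimethylsilyl)but-3-yn-2-ol
Product: 7 (R)-1-(triisopropylsilyloxy)but-3-yn-2-ol
Conditions: K2CO3 (cat.), MeOH, 0 °C
Reagents that add atoms: none
Why: Base-catalysed methanolysis cleaves only the C(sp)–Si bond; the hindered O-silyl ether and the stereocentre are not affected.

Step 5
Reactants: 7 (R)-1-(triisopropylsilyloxy)but-3-yn-2-ol
Product: 8 (R)-1-(triisopropylsilyloxy)but-3-yn-2-yl methanesulfonate
Conditions: MsCl, Et3N, CH2Cl2, −40 → 0 °C; used without storage
Reagents that add atoms: methanesulfonyl chloride, CS(=O)(=O)Cl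
Why: O-sulfonylation breaks no bond at the stereocentre, so the R configuration is retained.

Step 6
Reactants: 9 syringaldehyde
Product: 10 3,5-dimethoxy-4-(triisopropylsilyloxy)benzaldehyde
Conditions: TIPSCl, imidazole, DMF, rt → 40 °C
Reagents that add atoms: chlorotriisopropylsilane, CC(C)[Si](Cl)(C(C)C)C(C)C
Why: Silylation of an acidic, flanked phenol; the resulting aryl silyl ether is shielded by the two ortho methoxy groups and should survive alkoxide, heat and aqueous phosphate.

Step 7
Reactants: 8 (R)-1-(triisopropylsilyloxy)but-3-yn-2-yl methanesulfonate; 10 3,5-dimethoxy-4-(triisopropylsilyloxy)benzaldehyde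
Product: 12 (1R,2S)-1-[3,5-dimethoxy-4-(triisopropylsilyloxy)phenyl]-2-[(triisopropylsilyloxy)methyl]but-3-yn-1-ol, via allenylzinc reagent 11 (not isolated)
Conditions: Pd(OAc)2 (5 mol %), PPh3 (5 mol %), Et2Zn (3 equiv), THF, −78 → −20 °C; aq. NH4Cl
Reagents that add atoms: none
Why: Marshall propargylation: zerovalent palladium formed in situ displaces the mesylate in anti SN2′ fashion, transmetalation to zinc gives the axially chiral 11, and this adds to the aldehyde by a cyclic SE2′ transition state on the face bearing zinc. The net result is inversion at the former carbinol carbon, which sets C3 as S; the aryl group avoids the CH2OSi substituent in the six-membered transition state, which sets C2 as R (anti).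

Step 8
Reactants: 13 3,4,6-trichloropyridazine
Product: 14 3,6-dichloro-4-methoxypyridazine
Conditions: NaOMe (1.0 equiv), MeOH, 0 °C → rt
Reagents that add atoms: sodium methoxide, C[O-].[Na+]
Why: Nucleophilic aromatic substitution at C4, the most electrophilic position of 13 (para to a ring nitrogen and flanked by chlorine), so one equivalent of methoxide should react there.

Step 9
Reactants: 12 (1R,2S)-1-[3,5-dimethoxy-4-(triisopropylsilyloxy)phenyl]-2-[(triisopropylsilyloxy)methyl]but-3-yn-1-ol; 14 3,6-dichloro-4-methoxypyridazine
Product: 15 6-chloro-4-methoxy-3-{(1R,2S)-1-[3,5-dimethoxy-4-(triisopropylsilyloxy)phenyl]-2-[(triisopropylsilyloxy)methyl]but-3-yn-1-yloxy}pyridazine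
Conditions: NaH, THF–toluene, 0 °C; then 14, 0 °C → rt
Reagents that add atoms: none
Why: Addition–elimination SNAr by the alkoxide oxygen, so the carbinol centre keeps its configuration. Attack is expected at the carbon next to the methoxy group, because the remote C–Cl is deactivated (its activating ring nitrogen is para to the methoxy donor) and sodium can bridge the methoxy oxygen and the adjacent ring nitrogen; the triisopropylsilyl ether should not migrate to the alkoxide.

Step 10
Reactants: 15 6-chloro-4-methoxy-3-{(1R,2S)-1-[3,5-dimethoxy-4-(triisopropylsilyloxy)phenyl]-2-[(triisopropylsilyloxy)methyl]but-3-yn-1-yloxy}pyridazine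
Product: 17 (2R,3S)-5-chloro-2-[3,5-dimethoxy-4-(triisopropylsilyloxy)phenyl]-7-methoxy-3-[(triisopropylsilyloxy)methyl]-2,3-dihydro-1-benzofuran, via bicyclic diazene adduct 16 (not isolated)
Conditions: PhNEt2 (degassed, 0.02 M), 190 °C, pressure-rated sealed tube, Ar
Reagents that add atoms: none
Why: The electron-poor 1,2-diazine serves as the 4π component through its two carbon termini toward the tethered terminal alkyne in an intramolecular inverse-electron-demand Diels–Alder reaction; the closest known reaction type is the thermal cyclisation of 3-(alk-3-ynyloxy)pyridazines to 2,3-dihydrobenzofurans. The three-atom O1–C2–C3 tether can deliver the internal alkyne carbon only to the oxygen-bearing diazine carbon (bond C3a–C7a) and the terminal carbon only to the chlorine-bearing one (bond C4–C5), so the dihydrofuran ring closes as the five-membered ring fused across C3a–C7a in adduct 16. Ring A is closed by the same [4+2] event as a six-membered carbocycle and becomes aromatic when 16 loses N2 by retro-[4+2] cleavage, which makes the sequence irreversible. No stereocentre is created: the bridgehead carbons of 16 are transient and both faces of approach converge on 17. The step therefore needs only regioselectivity, which the tether and the fixed places of Cl (to C5) and OMe (to C7) secure, and survival of the preset C2/C3 pair, which has no enolisable neighbour. The chlorine lowers the diazine LUMO and the two tether substituents favour the folded conformer, which should offset the deactivating methoxy group. The weakly basic amine solvent removes traces of acid that could ionise the benzylic C2–O bond.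

Step 11
Reactants: 18 3,5-dihydroxybenzaldehyde
Product: 19 3,5-bis(triisopropylsilyloxy)benzaldehyde
Conditions: TIPSCl (2.4 equiv), imidazole, DMF, rt
Reagents that add atoms: chlorotriisopropylsilane, CC(C)[Si](Cl)(C(C)C)C(C)C
Why: Double silylation of unhindered phenols; triisopropylsilyl aryl ethers tolerate the lithium amide and the aqueous phosphate of the next two steps better than smaller silyl ethers.

Step 12
Reactants: 19 3,5-bis(triisopropylsilyloxy)benzaldehyde; 20 bis[(pinacolato)boryl]methane
Product: 21 2-[(E)-2-[3,5-bis(triisopropylsilyloxy)phenyl]ethenyl]-4,4,5,5-tetramethyl-1,3,2-dioxaborolane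
Conditions: LiTMP, THF, 0 °C; then 19, −78 °C → rt; aq. NH4Cl
Reagents that add atoms: none
Why: Boron–Wittig olefination: the α-boryl carbanion of 20 adds to the aldehyde and the adduct loses pinacol borate by syn B–O elimination, which should favour the trans alkenylboronate.

Step 13
Reactants: 17 (2R,3S)-5-chloro-2-[3,5-dimethoxy-4-(triisopropylsilyloxy)phenyl]-7-methoxy-3-[(triisopropylsilyloxy)methyl]-2,3-dihydro-1-benzofuran; 21 2-[(E)-2-[3,5-bis(triisopropylsilyloxy)phenyl]ethenyl]-4,4,5,5-tetramethyl-1,3,2-dioxaborolane
Product: 22 (2R,3S)-5-[(E)-2-[3,5-bis(triisopropylsilyloxy)phenyl]ethenyl]-2-[3,5-dimethoxy-4-(triisopropylsilyloxy)phenyl]-7-methoxy-3-[(triisopropylsilyloxy)methyl]-2,3-dihydro-1-benzofuran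
Conditions: Pd(OAc)2 (3 mol %), SPhos (6 mol %), K3PO4, toluene–H2O (10:1), 90 °C, Ar
Reagents that add atoms: none
Why: Suzuki–Miyaura coupling; the electron-rich biaryl phosphine makes oxidative addition into the electron-rich C5–Cl bond feasible, and transmetalation and reductive elimination retain the E geometry of the alkenylboronate. Neither stereocentre is near the reacting site.

Step 14
Reactants: 22 (2R,3S)-5-[(E)-2-[3,5-bis(triisopropylsilyloxy)phenyl]ethenyl]-2-[3,5-dimethoxy-4-(triisopropylsilyloxy)phenyl]-7-methoxy-3-[(triisopropylsilyloxy)methyl]-2,3-dihydro-1-benzofuran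
Product: 23 gnetucleistol F, 5-[(E)-2-[(2R,3S)-2-(4-hydroxy-3,5-dimethoxyphenyl)-3-(hydroxymethyl)-7-methoxy-2,3-dihydro-1-benzofuran-5-yl]ethenyl]benzene-1,3-diol
Conditions: TBAF (6 equiv), AcOH (6 equiv), THF, 0 °C → rt, Ar, dark
Reagents that add atoms: none
Why: Fluoride cleaves all four Si–O bonds; the acetic acid buffer keeps the phenols protonated, so the benzylic C2–O1 bond and the stilbene should not be exposed to phenolate or to strong acid.

## Compound list

1 | methyl glycolate | COC(=O)CO | starting material
2 | methyl 2-(triisopropylsilyloxy)acetate | COC(=O)CO[Si](C(C)C)(C(C)C)C(C)C | intermediate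
3 | trimethylsilylacetylene | C#C[Si](C)(C)C | starting material
4 | N-methoxy-N-methyl-2-(triisopropylsilyloxy)acetamide (not isolated) | CON(C)C(=O)CO[Si](C(C)C)(C(C)C)C(C)C | intermediate
5 | 1-(triisopropylsilyloxy)-4-(trimethylsilyl)but-3-yn-2-one | C[Si](C)(C)C#CC(=O)CO[Si](C(C)C)(C(C)C)C(C)C | intermediate
6 | (R)-1-(triisopropylsilyloxy)-4-(trimethylsilyl)but-3-yn-2-ol | C[Si](C)(C)C#C[C@@H](O)CO[Si](C(C)C)(C(C)C)C(C)C | intermediate
7 | (R)-1-(triisopropylsilyloxy)but-3-yn-2-ol | C#C[C@@H](O)CO[Si](C(C)C)(C(C)C)C(C)C | intermediate
8 | (R)-1-(triisopropylsilyloxy)but-3-yn-2-yl methanesulfonate | C#C[C@@H](OS(C)(=O)=O)CO[Si](C(C)C)(C(C)C)C(C)C | intermediate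
9 | syringaldehyde | COc1cc(C=O)cc(OC)c1O | starting material
10 | 3,5-dimethoxy-4-(triisopropylsilyloxy)benzaldehyde | COc1cc(C=O)cc(OC)c1O[Si](C(C)C)(C(C)C)C(C)C | intermediate
11 | ethyl[(aR)-4-(triisopropylsilyloxy)buta-1,2-dien-1-yl]zinc (not isolated) | CC[Zn]C([H])=[C@]=C([H])CO[Si](C(C)C)(C(C)C)C(C)C | intermediate
12 | (1R,2S)-1-[3,5-dimethoxy-4-(triisopropylsilyloxy)phenyl]-2-[(triisopropylsilyloxy)methyl]but-3-yn-1-ol | CC(C)[Si](C(C)C)(C(C)C)Oc1c(OC)cc([C@H](O)[C@H](CO[Si](C(C)C)(C(C)C)C(C)C)C#C)cc1OC | intermediate
13 | 3,4,6-trichloropyridazine | Clc1cc(Cl)c(Cl)nn1 | starting material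
14 | 3,6-dichloro-4-methoxypyridazine | COc1cc(Cl)nnc1Cl | intermediate
15 | 6-chloro-4-methoxy-3-{(1R,2S)-1-[3,5-dimethoxy-4-(triisopropylsilyloxy)phenyl]-2-[(triisopropylsilyloxy)methyl]but-3-yn-1-yloxy}pyridazine | CC(C)[Si](C(C)C)(C(C)C)Oc1c(OC)cc([C@H](Oc2nnc(Cl)cc2OC)[C@H](CO[Si](C(C)C)(C(C)C)C(C)C)C#C)cc1OC | intermediate
16 | bicyclic [4+2] adduct of 15: 2,3-diazabicyclo[2.2.2]octa-2,5,7-triene with N=N bridging the two former diazine carbons, Cl on one bridgehead, the O1–C2–C3 chain fused from the other bridgehead to the new C3a=C4 bridge, OMe on the third bridge; either bridgehead configuration (not isolated) | CC(C)[Si](C(C)C)(C(C)C)Oc1c(OC)cc(cc1OC)[C@@H]2OC34N=NC(Cl)(C=C3[C@H]2CO[Si](C(C)C)(C(C)C)C(C)C)C=C4OC | intermediate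
17 | (2R,3S)-5-chloro-2-[3,5-dimethoxy-4-(triisopropylsilyloxy)phenyl]-7-methoxy-3-[(triisopropylsilyloxy)methyl]-2,3-dihydro-1-benzofuran | CC(C)[Si](C(C)C)(C(C)C)Oc1c(OC)cc([C@@H]2Oc3c(OC)cc(Cl)cc3[C@H]2CO[Si](C(C)C)(C(C)C)C(C)C)cc1OC | intermediate
18 | 3,5-dihydroxybenzaldehyde | O=Cc1cc(O)cc(O)c1 | starting material
19 | 3,5-bis(triisopropylsilyloxy)benzaldehyde | O=Cc1cc(O[Si](C(C)C)(C(C)C)C(C)C)cc(O[Si](C(C)C)(C(C)C)C(C)C)c1 | intermediate
20 | bis[(pinacolato)boryl]methane | CC1(C)OB(CB2OC(C)(C)C(C)(C)O2)OC1(C)C | starting material
21 | 2-[(E)-2-[3,5-bis(triisopropylsilyloxy)phenyl]ethenyl]-4,4,5,5-tetramethyl-1,3,2-dioxaborolane | CC1(C)OB(/C=C/c2cc(O[Si](C(C)C)(C(C)C)C(C)C)cc(O[Si](C(C)C)(C(C)C)C(C)C)c2)OC1(C)C | intermediate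
22 | (2R,3S)-5-[(E)-2-[3,5-bis(triisopropylsilyloxy)phenyl]ethenyl]-2-[3,5-dimethoxy-4-(triisopropylsilyloxy)phenyl]-7-methoxy-3-[(triisopropylsilyloxy)methyl]-2,3-dihydro-1-benzofuran | CC(C)[Si](C(C)C)(C(C)C)Oc1c(OC)cc([C@@H]2Oc3c(OC)cc(/C=C/c4cc(O[Si](C(C)C)(C(C)C)C(C)C)cc(O[Si](C(C)C)(C(C)C)C(C)C)c4)cc3[C@H]2CO[Si](C(C)C)(C(C)C)C(C)C)cc1OC | intermediate
23 | gnetucleistol F | COc1cc([C@@H]2Oc3c(OC)cc(/C=C/c4cc(O)cc(O)c4)cc3[C@H]2CO)cc(OC)c1O | target

## Step count and least certain steps

Total step count: 14. Longest linear sequence: 10 steps (1, 2, 3, 4, 5, 7, 9, 10, 13, 14).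

Step 10 (key step). The cycloaddition may be outrun by thermal loss of the diazinone from C2, either by heterolysis of the benzylic C2–O bond or by syn-elimination through the ring nitrogen onto C3–H. The diazine methoxy group raises the required temperature, and the electron-rich aryl group at C2 stabilises positive charge there. The fallback lowers the electron density of that aryl group for the thermal step. It sets out from 15: fluoride cleavage of the aryl silyl ether in the presence of pivalic anhydride (CsF, Piv2O, DMF, 0 °C, so that the phenoxide is acylated as it forms) would give 6-chloro-4-methoxy-3-{(1R,2S)-1-[3,5-dimethoxy-4-(pivaloyloxy)phenyl]-2-[(triisopropylsilyloxy)methyl]but-3-yn-1-yloxy}pyridazine F1. Heating F1 as in step 10, now with more thermal latitude, would give (2R,3S)-5-chloro-2-[3,5-dimethoxy-4-(pivaloyloxy)phenyl]-7-methoxy-3-[(triisopropylsilyloxy)methyl]-2,3-dihydro-1-benzofuran F2. Reductive removal of the pivalate (DIBAL-H, CH2Cl2, −78 °C) would give (2R,3S)-5-chloro-2-(4-hydroxy-3,5-dimethoxyphenyl)-7-methoxy-3-[(triisopropylsilyloxy)methyl]-2,3-dihydro-1-benzofuran F3, and resilylation (TIPSCl, imidazole) comes back to the route at 17.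

Step 9. The bulky secondary alkoxide may be diverted to the remote C–Cl by steric repulsion from the methoxy group, which would lead to a ring A with the methoxy group at C6; slow substitution would also leave time for decomposition of the alkoxide. The fallback makes the two leaving groups unequal instead of relying on innate site preference. It sets out from 14: NaSMe (1 equiv, THF, 0 °C) would give 6-chloro-4-methoxy-3-(methylsulfanyl)pyridazine F4, separated from any regioisomer and assigned at this inexpensive stage. Oxidation (mCPBA, CH2Cl2) would give 6-chloro-4-methoxy-3-(methylsulfonyl)pyridazine F5, whose sulfonyl group is displaced by the sodium alkoxide of 12 far faster than chloride (THF, −40 °C). This comes back to the route at 15.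

Step 7. Anti selectivity may erode because an unbranched aromatic aldehyde discriminates less between the two cyclic transition states, and 11 may lose silanolate by 1,4-elimination through its propargyl form, depleting the reagent. The fallback uses an isolable, configurationally stable allenylboron reagent. It sets out from 7: ClCO2Me and pyridine would give (R)-methyl 1-(triisopropylsilyloxy)but-3-yn-2-yl carbonate F6. Copper-catalysed anti-SN2′ borylation (B2pin2, CuCl, Xantphos, KOt-Bu, THF) would give 4,4,5,5-tetramethyl-2-[(aR)-4-(triisopropylsilyloxy)buta-1,2-dien-1-yl]-1,3,2-dioxaborolane F7. Allenylboration of 10 (toluene, rt → 40 °C, optionally with catalytic diphenyl phosphate) through a closed chair transition state, followed by hydrolysis of the borate, comes back to the route at 12.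

Step 13. Oxidative addition into the electron-rich C5–Cl bond (para to O1) may be slow enough that protodeboronation or homocoupling consumes 21. The fallback is a Mizoroki–Heck arylation, which needs no boron reagent. It sets out from 19 and 17: Wittig methylenation of 19 (Ph3PCH3Br, KOt-Bu, THF) would give 3,5-bis(triisopropylsilyloxy)styrene F8, and its Heck reaction with 17 (Pd2(dba)3, P(t-Bu)3, Cy2NMe, dioxane, 110 °C) comes back to the route at 22.

Step 14. Cleavage of the hindered primary silyl ether may be sluggish, prolonging exposure of the phenol-rich stilbene to fluoride, during which phenolate oxidation or opening of C2–O1 through a quinone methide can set in. The fallback removes the robust silyl ethers before the stilbene exists. It sets out from 17: TBAF in THF would give (2R,3S)-5-chloro-2-(4-hydroxy-3,5-dimethoxyphenyl)-3-(hydroxymethyl)-7-methoxy-2,3-dihydro-1-benzofuran F9. Suzuki–Miyaura coupling of F9 with 21 (catalyst of step 13, extra K3PO4) would give 5-[(E)-2-[3,5-bis(triisopropylsilyloxy)phenyl]ethenyl]-(2R,3S)-2-(4-hydroxy-3,5-dimethoxyphenyl)-3-(hydroxymethyl)-7-methoxy-2,3-dihydro-1-benzofuran F10. Its two unhindered aryl silyl ethers should fall under very mild conditions (KF, MeOH, rt), which comes back to the route at 23.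

## Further compounds

F1 | step 10 | 6-chloro-4-methoxy-3-{(1R,2S)-1-[3,5-dimethoxy-4-(pivaloyloxy)phenyl]-2-[(triisopropylsilyloxy)methyl]but-3-yn-1-yloxy}pyridazine | CC(C)(C)C(=O)Oc1c(OC)cc([C@H](Oc2nnc(Cl)cc2OC)[C@H](CO[Si](C(C)C)(C(C)C)C(C)C)C#C)cc1OC
F2 | step 10 | (2R,3S)-5-chloro-2-[3,5-dimethoxy-4-(pivaloyloxy)phenyl]-7-methoxy-3-[(triisopropylsilyloxy)methyl]-2,3-dihydro-1-benzofuran | CC(C)(C)C(=O)Oc1c(OC)cc([C@@H]2Oc3c(OC)cc(Cl)cc3[C@H]2CO[Si](C(C)C)(C(C)C)C(C)C)cc1OC
F3 | step 10 | (2R,3S)-5-chloro-2-(4-hydroxy-3,5-dimethoxyphenyl)-7-methoxy-3-[(triisopropylsilyloxy)methyl]-2,3-dihydro-1-benzofuran | COc1cc([C@@H]2Oc3c(OC)cc(Cl)cc3[C@H]2CO[Si](C(C)C)(C(C)C)C(C)C)cc(OC)c1O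
F4 | step 9 | 6-chloro-4-methoxy-3-(methylsulfanyl)pyridazine | COc1cc(Cl)nnc1SC
F5 | step 9 | 6-chloro-4-methoxy-3-(methylsulfonyl)pyridazine | COc1cc(Cl)nnc1S(C)(=O)=O
F6 | step 7 | (R)-methyl 1-(triisopropylsilyloxy)but-3-yn-2-yl carbonate | C#C[C@@H](OC(=O)OC)CO[Si](C(C)C)(C(C)C)C(C)C
F7 | step 7 | 4,4,5,5-tetramethyl-2-[(aR)-4-(triisopropylsilyloxy)buta-1,2-dien-1-yl]-1,3,2-dioxaborolane | CC1(C)OB(C([H])=[C@]=C([H])CO[Si](C(C)C)(C(C)C)C(C)C)OC1(C)C
F8 | step 13 | 3,5-bis(triisopropylsilyloxy)styrene | C=Cc1cc(O[Si](C(C)C)(C(C)C)C(C)C)cc(O[Si](C(C)C)(C(C)C)C(C)C)c1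
F9 | step 14 | (2R,3S)-5-chloro-2-(4-hydroxy-3,5-dimethoxyphenyl)-3-(hydroxymethyl)-7-methoxy-2,3-dihydro-1-benzofuran | COc1cc([C@@H]2Oc3c(OC)cc(Cl)cc3[C@H]2CO)cc(OC)c1O
F10 | step 14 | (2R,3S)-5-[(E)-2-[3,5-bis(triisopropylsilyloxy)phenyl]ethenyl]-2-(4-hydroxy-3,5-dimethoxyphenyl)-3-(hydroxymethyl)-7-methoxy-2,3-dihydro-1-benzofuran | COc1cc([C@@H]2Oc3c(OC)cc(/C=C/c4cc(O[Si](C(C)C)(C(C)C)C(C)C)cc(O[Si](C(C)C)(C(C)C)C(C)C)c4)cc3[C@H]2CO)cc(OC)c1O
A1 | alternative 1 | methyl (2R,3S)-cis-5-bromo-2-[3,5-dimethoxy-4-(triisopropylsilyloxy)phenyl]-7-methoxy-2,3-dihydro-1-benzofuran-3-carboxylate | COc1cc([C@@H]2Oc3c(OC)cc(Br)cc3[C@@H]2C(=O)OC)cc(OC)c1O[Si](C(C)C)(C(C)C)C(C)C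
A2 | alternative 1 | methyl 2-[5-bromo-2-{[3,5-dimethoxy-4-(triisopropylsilyloxy)phenyl]methoxy}-3-methoxyphenyl]-2-diazoacetate | COC(=O)C(=[N+]=[N-])c1cc(Br)cc(OC)c1OCc1cc(OC)c(O[Si](C(C)C)(C(C)C)C(C)C)c(OC)c1
A3 | alternative 2 | (2R,3S)-trans-5-bromo-2-(4-hydroxy-3,5-dimethoxyphenyl)-3-(hydroxymethyl)-7-methoxy-2,3-dihydro-1-benzofuran | COc1cc([C@@H]2Oc3c(OC)cc(Br)cc3[C@H]2CO)cc(OC)c1O
A4 | alternative 2 | (2S)-2-(5-bromo-2-hydroxy-3-methoxyphenyl)-1-(4-hydroxy-3,5-dimethoxyphenyl)propane-1,3-diol, both C1 epimers | COc1cc(C(O)[C@H](CO)c2cc(Br)cc(OC)c2O)cc(OC)c1O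
A5 | alternative 3 | methyl (2R,3S)-trans-3-[(tert-butyldimethylsilyloxy)methyl]-2-[3,5-dimethoxy-4-(pivaloyloxy)phenyl]-7-methoxy-2,3-dihydro-1-benzofuran-5-carboxylate | CC(C)(C)C(=O)Oc1c(OC)cc([C@@H]2Oc3c(OC)cc(C(=O)OC)cc3[C@H]2CO[Si](C)(C)C(C)(C)C)cc1OC
A6 | alternative 3 | cis-(2S,3R)-3-[(tert-butyldimethylsilyloxy)methyl]-2-[3,5-dimethoxy-4-(pivaloyloxy)phenyl]oxirane | CC(C)(C)C(=O)Oc1c(OC)cc([C@@H]2O[C@@H]2CO[Si](C)(C)C(C)(C)C)cc1OC
A7 | alternative 3 | methyl 4-iodo-3-methoxybenzoate | COC(=O)c1ccc(I)c(OC)c1
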